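# Proposed total synthesis of CNP0108636.1 by anionic oxy-Cope ring expansion

## Analysis of the target

Target 39 is a germacrane: a ten-membered carbocycle (C1 to C10) in which an oxygen bridges C3 and C10. The bridge closes a 3(2H)-furanone (C1 ketone, C2=C3 enol ether, C10 quaternary with the C14 methyl). A trans-fused α-methylene-γ-butyrolactone sits on C6/C7 (oxygen on C6, C11 to C13), an angelate on O8 and a hydroxymethyl group (C15) on C4. The five stereocentres are 4S, 6R, 7S, 8R and 10S. With the ring drawn C1 to C10 clockwise, the lactone oxygen and C14 lie on one face and C11, O8, O10 and C15 on the other. C6, C7 and C8 are contiguous, C10 is separated from them by C9, and C4 is remote from all of them. C4 is also a vinylogous α-position of the furanone and can epimerise. The exocyclic methylene lactone (Michael acceptor), the angelate (Z to E isomerisation), the base-labile furanone and the free primary alcohol limit what the late steps may use. The hard problems are the medium ring, the control of the isolated C4 centre and the order of the carbonyl chemistry at the end. The strategy rests on one pattern: the C1 carbonyl, the C3–C4 bond and the C6 carbon are spaced as a (3,3) shift leaves them when C1 and C6 were once bonded in a cyclohexane made of C1, C6, C7, C8, C9 and C10, and O8 and O10 are cis-1,3 on that six-membered ring.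

## Retrosynthetic reasoning

**Endgame protecting groups.** The C15 silyl ether of 38 is removed last, and the angelate of 38 is cut back to alcohol 35 and angelic acid 36. The ester goes on late because it would not survive enolate, hydride or peracid chemistry, and the silyl ether keeps the primary hydroxyl out of the acylation.

**Furanone.** The O10–C3 bond of 35 is cut to give 1,3-diketone 34, whose C8/C10 acetonide hides the tertiary hydroxyl. One acid treatment must remove the acetonide and cyclodehydrate, so the bridge and the enol ether arise together without a separate oxygen-transfer step.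

**C1/C3 oxygenation.** Diketone 34 goes back to diol 33 and then to silane 32 by exchanging C3–O for C3–Si. Silicon is used at C3 because an oxygen there would be β to the enolate formed in the ring expansion and would be eliminated; a C–Si bond survives and is oxidised with retention later.

**Exocyclic methylene.** C13 of 32 is removed to give lactone 29, and the C1 alcohol of 29 is the reduced form of ketone 28. The methylenation needs a lactone enolate, so the more acidic C1 ketone is masked as the alcohol, which is re-oxidised together with C3–OH at no extra cost.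

**Lactone.** The C12 carbonyl of 28 is taken back to the 1,4-diol 27, and the C6–O bond of 27 to the (E)-alkene 24. Halolactonisation was considered and rejected. In a trans-cyclodecene the side-chain nucleophile and an external electrophile both need the one exposed alkene face, while an anti addition would put one of them inside the ring. The forward reaction therefore has to deliver oxygen to C6 and hydrogen to C5 from the same face, from the C12 oxygen, which is done through a silicon tether.

**Ring expansion (key disconnection).** In 24 (as its protected form 23) the C3–C4 bond is cut and C1–C6 is reconnected, giving cyclohexanol 20. This is the only disconnection that turns the ten-membered ring into a six-membered one and at the same time derives C4 from alkene geometry. The forward step must pass through one chair with both alkenyl groups equatorial.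

**Six-membered ring, oxygen pattern.** The Z-alkene of 20 comes from alkyne 19. The acetonide and the C12 ether of 19 come from triol 17. The C8 carbinol of 17 comes from ketone 15, and the tertiary C10 hydroxyl of 15 from epoxy ketone 14. Each oxygen is thus introduced by a reagent that adds anti to an existing axial oxygen or equatorially to a ketone, which is the natural sense on this ring.

**Six-membered ring, carbon substituents.** The C7–C11 bond of 13 is cut (enolate alkylation with a two-carbon ester unit, trans to C6) to give 12 and then 11. The C6–C5 bond of 11 is cut to quinol 7 and alkyne 9. The forward reaction is an alkoxide-directed conjugate alkynylation that places the alkyne cis to the C1 hydroxyl.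

**First stereocentre.** The C1–C2 bond of 7 is cut to dienone 2 and ethynylsilane 3. The vinyl group is added before any other centre exists, because a later addition to a C1 ketone flanked by an axial C10 oxygen would come from the wrong face. Dienone 2 comes from phenol 1.

## Alternatives that were turned down

**Alternative 1: carboxylate-directed C–H lactonisation.** The lactone O–C6 bond would be made last, by oxidising the C6–H bond that lies γ to a free C12 carboxylic acid on the complete furanone bicycle. The forward key step uses Mn(OTf)2, a chiral bis(pyrrolidine)bis(pyridine) ligand and H2O2, and gives A1.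
- For: C6 needs no earlier functional group, and the carboxylate itself steers the oxidant. The other γ-position, C8, is switched off by its acyloxy group.
- Against: C6 is an unactivated methylene in a molecule that also offers the tertiary allylic C4–H, C9–H2 and an electron-rich enol ether. Electron-poor protecting groups and a C13 acetoxymethyl placeholder have to be carried and then exchanged. The step makes only the five-membered ring, so the ten-membered skeleton must come from elsewhere.
- Comparison: it is stronger in redox economy at C6, where the chosen route spends two steps. The chosen route offers a key step that builds the carbocycle and C4 through a pericyclic transition state instead of discrimination among similar C–H bonds.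

**Alternative 2: allylchromium ring closure at C5–C6.** The ring would be closed at C5–C6. CrCl2 turns an allylic bromide on the furanone side into an allylchromium that adds to a C6 aldehyde (Nozaki–Hiyama–Kishi type) and gives A2, with C4 as an exocyclic methylene.
- For: the furanone and the C6–C8 fragment are made separately, the angelate is tolerated, and C6–OH is formed where the lactone needs it.
- Against: a strained ten-membered ring is closed end to end, and C6 is set in a macrocyclic transition state. The C4 stereocentre and C15–OH must afterwards come from anti-Markovnikov hydration of a 1,1-disubstituted alkene conjugated to the furanone, in the presence of the C11=C13 methylene, with both chemoselectivity and face selectivity open.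
- Comparison: it is more convergent and needs no late unmasking of the furanone. The chosen route is linear, but C4 and the (E)-alkene come out of one concerted step with a predictable sense.

**Alternative 3: tethered vinyl-radical cyclisation.** C7–C11 and C8–O would be cut. Bu3SnH with excess TEMPO converts an O6 bromoacetal of the bicyclic furanone into a C11 vinyl radical that adds to C7, and the C8 radical is trapped, giving A3.
- For: the methylene-bearing C11 to C13 unit arrives intact, so no enolate methylenation is needed at the end. O8 is introduced in the same neutral step.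
- Against: C7 and C8 are both set by radical events on a flexible medium ring, C8 by an untethered trap. The vinyl radical can be reduced, shift hydrogen or add across the ring to the furanone enone. N–O cleavage, acetal oxidation and acylation follow.
- Comparison: it is stronger in how the methylene lactone is delivered. The chosen route sets C7 and C8 on a rigid cyclohexane, where their control is routine, before the ring is expanded.

Key step: step 12

Assumption: germacrane numbering (C1 to C15 as in 39) is used for every intermediate, including the six-membered-ring compounds; the SMILES strings fix all configurations.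
Assumption: alcohols 29 to 33 are carried as the mixture of C1 epimers that step 15 gives, since this centre becomes a carbonyl again in step 18.
Assumption: the antipode of the bis(sulfonamide) ligand in step 2 is the one that gives the (1R)-carbinol; this has to be established on the first run.

## Route

Step 1
Reactants: 1 4-methoxy-2-methylphenol
Product: 2 4,4-dimethoxy-2-methylcyclohexa-2,5-dien-1-one
Conditions: PhI(OAc)2, MeOH, 0 °C to rt
Reagents that add atoms: methanol, CO
Why: Oxidative dearomatisation of a para-alkoxyphenol by a trivalent iodine reagent; methanol captures the phenoxenium ion para to the oxygen and gives the quinone monoketal, whose free carbonyl is the future C1 next to the methyl-bearing C10.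

Step 2
Reactants: 2 4,4-dimethoxy-2-methylcyclohexa-2,5-dien-1-one; 3 ethynyl(dimethyl)phenylsilane
Product: 7 (4R)-4-[(E)-2-(dimethylphenylsilyl)ethenyl]-4-hydroxy-3-methylcyclohexa-2,5-dien-1-one, via vinylzirconocene 4 (not isolated), via vinylzinc 5 (not isolated), via quinol ketal 6 (not isolated)
Conditions: 3, Cp2Zr(H)Cl, CH2Cl2, rt; Me2Zn, toluene, −78 °C; then 2, Ti(OiPr)4, bis(hydroxycamphorsulfonamide) ligand of trans-cyclohexane-1,2-diamine (10 mol %), rt; aq. NH4Cl; then 10% aq. oxalic acid, THF, 0 °C
Reagents that add atoms: water, O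
Why: syn-Hydrozirconation fixes the E geometry, Zr-to-Zn exchange gives the alkenylzinc, and the titanium/bis(sulfonamide)-catalysed asymmetric 1,2-addition of an alkenylzinc to a ketone should set C1, the catalyst telling the methyl-substituted flank of the ketone from the unsubstituted one. Mild aqueous acid then hydrolyses the ketal to the dienone without ionising the tertiary carbinol.

Step 3
Reactants: 8 prop-2-yn-1-ol
Product: 9 tert-butyl(diphenyl)(prop-2-yn-1-yloxy)silane
Conditions: t-BuPh2SiCl, imidazole, CH2Cl2, rt
Reagents that add atoms: tert-butyl(chloro)diphenylsilane, CC(C)(C)[Si](Cl)(c1ccccc1)c1ccccc1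
Why: Silyl ether formation; the bulky group on the future O15 should survive every later step and is removed last.

Step 4
Reactants: 7 (4R)-4-[(E)-2-(dimethylphenylsilyl)ethenyl]-4-hydroxy-3-methylcyclohexa-2,5-dien-1-one; 9 tert-butyl(diphenyl)(prop-2-yn-1-yloxy)silane
Product: 11 (4R,5R)-5-[3-(tert-butyldiphenylsilyloxy)prop-1-ynyl]-4-[(E)-2-(dimethylphenylsilyl)ethenyl]-4-hydroxy-3-methylcyclohex-2-en-1-one, via alkynylmagnesium bromide 10 (not isolated)
Conditions: 9, EtMgBr, THF, 40 °C; then 7, THF, −78 to 0 °C (3 equiv of 10); aq. NH4Cl
Reagents that add atoms: none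
Why: Alkoxide-directed (ligand-assisted) conjugate addition of a Grignard reagent to a 4-hydroxycyclohexadienone: the magnesium alkoxide of 7 binds a second alkynylmagnesium and hands it to C6 on the hydroxyl face, so the alkyne ends cis to the C1 oxygen. The unsubstituted β-carbon C6 should react rather than the methylated C10.

Step 5
Reactants: 11 (4R,5R)-5-[3-(tert-butyldiphenylsilyloxy)prop-1-ynyl]-4-[(E)-2-(dimethylphenylsilyl)ethenyl]-4-hydroxy-3-methylcyclohex-2-en-1-one
Product: 12 the C1 trimethylsilyl ether of 11
Conditions: Me3SiCl, imidazole, DMF, rt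
Reagents that add atoms: chlorotrimethylsilane, C[Si](C)(C)Cl
Why: Silylation of the tertiary alcohol removes the acidic proton before enolate formation and turns the C1 oxygen into a bulky, non-directing group for the epoxidation of step 7.

Step 6
Reactants: 12 the C1 trimethylsilyl ether of 11
Product: 13 enone 12 alkylated at C7 by CH2CO2t-Bu trans to the C6 alkynyl group
Conditions: LiN(i-Pr)2, THF, −78 °C; BrCH2CO2t-Bu, DMPU, −78 to −30 °C
Reagents that add atoms: tert-butyl bromoacetate, CC(C)(C)OC(=O)CBr
Why: Kinetic α′-deprotonation of the enone gives the cross-conjugated C7 enolate, and enolate alkylation should occur anti to the neighbouring C6 alkynyl group. The trans product is also the more stable one at this epimerisable centre.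

Step 7
Reactants: 13 enone 12 alkylated at C7 by CH2CO2t-Bu trans to the C6 alkynyl group
Product: 14 C9–C10 epoxy ketone with the epoxide oxygen trans to the C1 silyloxy group
Conditions: t-BuOOH, PhCH2NMe3 OH, THF, 0 °C to rt
Reagents that add atoms: tert-butyl hydroperoxide, CC(C)(C)OO
Why: Weitz–Scheffer nucleophilic epoxidation: the peroxide anion should add axially to C10 anti to the pseudoaxial C1–OSiMe3 bond and the enolate closes on the same face, which sets C10 with its oxygen trans to O1.

Step 8
Reactants: 14 C9–C10 epoxy ketone with the epoxide oxygen trans to the C1 silyloxy group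
Product: 15 β-hydroxy ketone with the tertiary C10 hydroxyl and a C9 methylene
Conditions: SmI2, THF/MeOH, −90 °C
Reagents that add atoms: none
Why: Single-electron reduction of an α,β-epoxy ketone by divalent samarium cleaves the Cα–O bond (C9–O) only; the C10–O bond is untouched, so its configuration is kept, and alkyne, ester and vinylsilane are inert.

Step 9
Reactants: 15 β-hydroxy ketone with the tertiary C10 hydroxyl and a C9 methylene
Product: 17 triol with C8–OH cis to C10–OH and a primary C12–OH, via hydroxy ester 16 (not isolated)
Conditions: LiBH(s-Bu)3, THF, −78 °C; then LiAlH4, −78 to 0 °C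
Reagents that add atoms: none
Why: The bulky trialkylborohydride should attack the C8 ketone along the equatorial path, the axial path being blocked by the axial C10 oxygen, and so give the axial alcohol cis to O10 and to the C7 side chain. LiAlH4 then reduces the tert-butyl ester to the primary alcohol.

Step 10
Reactants: 17 triol with C8–OH cis to C10–OH and a primary C12–OH
Product: 19 alkynyl tertiary alcohol with C8/C10 acetonide and C12 O-(2-methoxyprop-2-yl) ether, via silyl ether 18 (not isolated)
Conditions: CH2=C(OMe)CH3, PPTS, CH2Cl2, 0 °C; then K2CO3, MeOH, rt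
Reagents that add atoms: 2-methoxypropene, C=C(C)OC
Why: Acid-catalysed acetal formation: the cis-1,3-diaxial O8/O10 diol closes to the acetonide and the primary alcohol adds to a second enol ether to give the base-stable MOP ether. Basic methanol then cleaves only the trimethylsilyl ether and frees the tertiary C1 hydroxyl.

Step 11
Reactants: 19 alkynyl tertiary alcohol with C8/C10 acetonide and C12 O-(2-methoxyprop-2-yl) ether
Product: 20 1,2-dialkenylcyclohexanol carrying the (E)-silylvinyl group on C1 and the (Z)-3-silyloxypropenyl group on C6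
Conditions: H2 (1 atm), Pd/CaCO3 poisoned with Pb(OAc)2, quinoline, EtOAc, rt
Reagents that add atoms: none
Why: Semi-hydrogenation of the alkyne on poisoned palladium adds hydrogen syn and should stop at the Z-alkene; the vinylsilane and the silyl ethers are not touched.

Step 12
Reactants: 20 1,2-dialkenylcyclohexanol carrying the (E)-silylvinyl group on C1 and the (Z)-3-silyloxypropenyl group on C6
Product: 24 (E)-cyclodec-5-enone with C3 SiMe2Ph and C4 CH2OSi(t-Bu)Ph2 and a free C12 hydroxyl, via potassium alkoxide 21 (not isolated), via potassium enolate 22 (not isolated), via MOP-protected cyclodecenone 23 (not isolated)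
Conditions: KN(SiMe3)2 (1.2 equiv), 18-crown-6, THF, −78 to 0 °C; aq. NH4Cl; then PPTS, MeOH, 0 °C
Reagents that add atoms: none
Why: Deprotonation gives alkoxide 21, whose negative charge weakens the C1–C6 bond, and the 1,5-diene C3=C2–C1–C6–C5=C4 undergoes a charge-accelerated [3,3] shift to enolate 22, which is protonated to ketone 23; brief acidic methanol then removes the MOP ether. The closest known reaction type is the anionic oxy-Cope ring expansion of trans-1,2-divinylcyclohexanols to (E)-cyclodec-5-enones. The ten-membered ring is formed by ring expansion and not by an end-to-end cyclisation: in a six-membered chair transition state C3–C4 forms while C1–C6 breaks, so the new ring is the periphery of the two fused six-membered arrays. C4 is controlled by the Z geometry of its alkene, which places C15 axial in the chair, together with the fixed configurations of C1 and C6, which decide which alkene faces meet. C3 is controlled by the E geometry of the vinylsilane (silicon equatorial) and is erased later. The C5=C6 alkene should be E because C7 is equatorial in the chair. The step needs chair over boat, and this is secured by the two alkenyl groups being equatorial and gauche on a cyclohexane whose chair is fixed by the three equatorial carbon substituents and the diaxial acetonide. Silicon instead of oxygen at C3 keeps the enolate from β-elimination.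

Step 13
Reactants: 24 (E)-cyclodec-5-enone with C3 SiMe2Ph and C4 CH2OSi(t-Bu)Ph2 and a free C12 hydroxyl
Product: 27 C6/C12 diol with a C5 methylene, via hydrosilyl ether 25 (not isolated), via oxasilinane 26 (not isolated)
Conditions: (HMe2Si)2NH, 60 °C; Pt2[(CH2=CHSiMe2)2O]3 (1 mol %), toluene, 50 °C; then H2O2, KF, KHCO3, THF/MeOH, rt
Reagents that add atoms: hydrogen peroxide, OO
Why: Tethered (intramolecular) hydrosilylation followed by Tamao oxidation: the Si–H bond of the C12 silyl ether should add syn across C5=C6 through the six-membered exo mode, silicon to C6 and hydrogen to C5, on the alkene face where the C7 side chain lies, with C8 equatorial on the forming ring, which is the trans-fused arrangement. Oxidation replaces C–Si by C–O with retention; the C3 phenyldimethylsilyl group has no heteroatom on silicon and is inert here.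

Step 14
Reactants: 27 C6/C12 diol with a C5 methylene
Product: 28 trans-fused γ-lactone still carrying the C1 ketone and C3 SiMe2Ph
Conditions: TEMPO (20 mol %), PhI(OAc)2, CH2Cl2, rt
Reagents that add atoms: none
Why: Oxoammonium oxidation of the primary alcohol to the aldehyde, which closes to the lactol with the C6 hydroxyl and is oxidised on to the γ-lactone (oxidative lactonisation of a 1,4-diol); the secondary alcohol alone reacts much more slowly.

Step 15
Reactants: 28 trans-fused γ-lactone still carrying the C1 ketone and C3 SiMe2Ph
Product: 29 C1 alcohol of lactone 28 as a mixture of C1 epimers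
Conditions: NaBH4, MeOH, −20 °C
Reagents that add atoms: none
Why: Chemoselective borohydride reduction of the ketone beside the lactone; it masks the C1 carbonyl, whose C2 protons would otherwise be removed before the lactone α-proton in step 16.

Step 16
Reactants: 29 C1 alcohol of lactone 28 as a mixture of C1 epimers
Product: 32 α-methylene lactone, via Mannich base 30 (not isolated), via ammonium iodide 31 (not isolated)
Conditions: LiN(i-Pr)2 (2.5 equiv), THF, −78 °C; CH2=NMe2 I; then MeI, MeOH, rt; then aq. NaHCO3, CH2Cl2
Reagents that add atoms: N,N-dimethylmethyleneiminium iodide, C=[N+](C)C.[I-]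
Why: Mannich aminomethylation of the lactone lithium enolate (the C1 alkoxide is a spectator), N-methylation and base-induced elimination of trimethylamine give the exocyclic methylene.

Step 17
Reactants: 32 α-methylene lactone
Product: 33 C1/C3 diol
Conditions: Hg(OAc)2, AcOOH, AcOH, NaOAc, rt
Reagents that add atoms: peracetic acid, CC(=O)OO
Why: Fleming–Tamao oxidation: ipso-mercuration removes the phenyl group from the less hindered silicon and peracid then moves C3 from silicon to oxygen with retention. The tert-butyldiphenylsilyl ether is too hindered to react and the electron-poor methylene is not epoxidised by peracid.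

Step 18
Reactants: 33 C1/C3 diol
Product: 34 cyclodecane-1,3-dione with C8/C10 acetonide
Conditions: Dess–Martin periodinane, NaHCO3, CH2Cl2, 0 °C to rt
Reagents that add atoms: none
Why: Double oxidation of the 1,3-diol by a pentavalent iodine reagent under buffered, non-basic conditions, chosen so that C4, now α to a carbonyl, is not epimerised.

Step 19
Reactants: 34 cyclodecane-1,3-dione with C8/C10 acetonide
Product: 35 furanone with free C8 hydroxyl and C15 silyl ether
Conditions: CF3CO2H, H2O, CH2Cl2, 0 °C to rt
Reagents that add atoms: none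
Why: Acid hydrolysis of the acetonide frees the tertiary C10 hydroxyl, which adds to the C3 carbonyl (five-membered hemiketal) and loses water to give the 3(2H)-furanone (acid-catalysed cyclodehydration of an α′-hydroxy-1,3-diketone). Hemiketals of the C8 hydroxyl are reversible and the conjugated furanone should be the thermodynamic product.

Step 20
Reactants: 35 furanone with free C8 hydroxyl and C15 silyl ether; 36 angelic acid
Product: 38 C15 O-tert-butyldiphenylsilyl ether of the target, via mixed anhydride 37 (not isolated)
Conditions: 36, 2,4,6-Cl3C6H2COCl, Et3N, toluene, rt; then 35, toluene, 80 °C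
Reagents that add atoms: none
Why: Yamaguchi esterification through the mixed anhydride, run without a nucleophilic pyridine catalyst so that the Z double bond of the angelate should not isomerise; C8–OH is the only free hydroxyl.

Step 21
Reactants: 38 C15 O-tert-butyldiphenylsilyl ether of the target
Product: 39 CNP0108636.1
Conditions: HF·pyridine, pyridine, THF, 0 °C to rt
Reagents that add atoms: none
Why: Fluoride cleavage of the silyl ether under buffered, non-basic conditions, which the angelate, the methylene lactone and the furanone should tolerate.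

## Compound list

1 | 4-methoxy-2-methylphenol | Cc1cc(OC)ccc1O | starting material
2 | 4,4-dimethoxy-2-methylcyclohexa-2,5-dien-1-one | CC1=CC(OC)(OC)C=CC1=O | intermediate
3 | ethynyl(dimethyl)phenylsilane | C#C[Si](C)(C)c1ccccc1 | starting material
4 | chlorobis(cyclopentadienyl)[(E)-2-(dimethylphenylsilyl)ethenyl]zirconium | Cl[Zr](/C=C/[Si](C)(C)c1ccccc1)(C1C=CC=C1)C1C=CC=C1 | intermediate
5 | methyl[(E)-2-(dimethylphenylsilyl)ethenyl]zinc | C[Zn]/C=C/[Si](C)(C)c1ccccc1 | intermediate
6 | (1R)-1-[(E)-2-(dimethylphenylsilyl)ethenyl]-4,4-dimethoxy-2-methylcyclohexa-2,5-dien-1-ol | COC1(OC)C=C[C@@](O)(/C=C/[Si](C)(C)c2ccccc2)C(C)=C1 | intermediate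
7 | (4R)-4-[(E)-2-(dimethylphenylsilyl)ethenyl]-4-hydroxy-3-methylcyclohexa-2,5-dien-1-one | O=C1C=C[C@@](O)(/C=C/[Si](C)(C)c2ccccc2)C(C)=C1 | intermediate
8 | prop-2-yn-1-ol | C#CCO | starting material
9 | tert-butyl(diphenyl)(prop-2-yn-1-yloxy)silane | C#CCO[Si](c1ccccc1)(c1ccccc1)C(C)(C)C | intermediate
10 | [3-(tert-butyldiphenylsilyloxy)prop-1-ynyl]magnesium bromide | Br[Mg]C#CCO[Si](c1ccccc1)(c1ccccc1)C(C)(C)C | intermediate
11 | (4R,5R)-5-[3-(tert-butyldiphenylsilyloxy)prop-1-ynyl]-4-[(E)-2-(dimethylphenylsilyl)ethenyl]-4-hydroxy-3-methylcyclohex-2-en-1-one (alkynyl cis to OH) | O=C1C[C@H](C#CCO[Si](c2ccccc2)(c2ccccc2)C(C)(C)C)[C@@](O)(/C=C/[Si](C)(C)c2ccccc2)C(C)=C1 | intermediate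
12 | C1 trimethylsilyl ether of 11 | O=C1C[C@H](C#CCO[Si](c2ccccc2)(c2ccccc2)C(C)(C)C)[C@@](O[Si](C)(C)C)(/C=C/[Si](C)(C)c2ccccc2)C(C)=C1 | intermediate
13 | enone 12 with CH2CO2t-Bu on C7, trans to the C6 alkynyl group | O=C1[C@@H](CC(=O)OC(C)(C)C)[C@H](C#CCO[Si](c2ccccc2)(c2ccccc2)C(C)(C)C)[C@@](O[Si](C)(C)C)(/C=C/[Si](C)(C)c2ccccc2)C(C)=C1 | intermediate
14 | C9–C10 epoxy ketone, epoxide oxygen trans to C1–OSiMe3 | O=C1[C@@H](CC(=O)OC(C)(C)C)[C@H](C#CCO[Si](c2ccccc2)(c2ccccc2)C(C)(C)C)[C@@](O[Si](C)(C)C)(/C=C/[Si](C)(C)c2ccccc2)[C@@]3(C)O[C@@H]13 | intermediate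
15 | β-hydroxy ketone (C8 ketone, tertiary C10–OH trans to C1–OSiMe3) | O=C1[C@@H](CC(=O)OC(C)(C)C)[C@H](C#CCO[Si](c2ccccc2)(c2ccccc2)C(C)(C)C)[C@@](O[Si](C)(C)C)(/C=C/[Si](C)(C)c2ccccc2)[C@@](C)(O)C1 | intermediate
16 | C8 alcohol (cis to C10–OH) still carrying the tert-butyl ester | O[C@H]1[C@@H](CC(=O)OC(C)(C)C)[C@H](C#CCO[Si](c2ccccc2)(c2ccccc2)C(C)(C)C)[C@@](O[Si](C)(C)C)(/C=C/[Si](C)(C)c2ccccc2)[C@@](C)(O)C1 | intermediate
17 | triol: C8–OH and C10–OH cis-1,3, primary C12–OH, C1–OSiMe3 | O[C@H]1[C@@H](CCO)[C@H](C#CCO[Si](c2ccccc2)(c2ccccc2)C(C)(C)C)[C@@](O[Si](C)(C)C)(/C=C/[Si](C)(C)c2ccccc2)[C@@](C)(O)C1 | intermediate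
18 | C8/C10 acetonide, C12 O-MOP ether, C1 O-SiMe3 ether | C[Si](C)(C)O[C@@]1(/C=C/[Si](C)(C)c2ccccc2)[C@@H](C#CCO[Si](c2ccccc2)(c2ccccc2)C(C)(C)C)[C@H](CCOC(C)(C)OC)[C@H]2C[C@]1(C)OC(C)(C)O2 | intermediate
19 | alkynyl tertiary alcohol: as 18 with free C1–OH | O[C@@]1(/C=C/[Si](C)(C)c2ccccc2)[C@@H](C#CCO[Si](c2ccccc2)(c2ccccc2)C(C)(C)C)[C@H](CCOC(C)(C)OC)[C@H]2C[C@]1(C)OC(C)(C)O2 | intermediate
20 | 1,2-dialkenylcyclohexanol: C1 (E)-2-(dimethylphenylsilyl)ethenyl and OH, C6 (Z)-3-(tert-butyldiphenylsilyloxy)prop-1-enyl, C7 CH2CH2O-MOP, C8/C10 acetonide | O[C@@]1(/C=C/[Si](C)(C)c2ccccc2)[C@@H](/C=C\CO[Si](c2ccccc2)(c2ccccc2)C(C)(C)C)[C@H](CCOC(C)(C)OC)[C@H]2C[C@]1(C)OC(C)(C)O2 | intermediate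
21 | potassium alkoxide of 20 | [K+].[O-][C@@]1(/C=C/[Si](C)(C)c2ccccc2)[C@@H](/C=C\CO[Si](c2ccccc2)(c2ccccc2)C(C)(C)C)[C@H](CCOC(C)(C)OC)[C@H]2C[C@]1(C)OC(C)(C)O2 | intermediate
22 | potassium enolate of the ring-expanded ketone | [K+].[O-]/C1=C\[C@H]([Si](C)(C)c2ccccc2)[C@H](CO[Si](c2ccccc2)(c2ccccc2)C(C)(C)C)/C=C/[C@H](CCOC(C)(C)OC)[C@H]2C[C@]1(C)OC(C)(C)O2 | intermediate
23 | (E)-cyclodec-5-enone with C3 SiMe2Ph, C4 CH2OSi(t-Bu)Ph2, C12 O-MOP, C8/C10 acetonide | O=C1C[C@H]([Si](C)(C)c2ccccc2)[C@H](CO[Si](c2ccccc2)(c2ccccc2)C(C)(C)C)/C=C/[C@H](CCOC(C)(C)OC)[C@H]2C[C@]1(C)OC(C)(C)O2 | intermediate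
24 | (E)-cyclodec-5-enone as 23 with free C12–OH | O=C1C[C@H]([Si](C)(C)c2ccccc2)[C@H](CO[Si](c2ccccc2)(c2ccccc2)C(C)(C)C)/C=C/[C@H](CCO)[C@H]2C[C@]1(C)OC(C)(C)O2 | intermediate
25 | C12 O-dimethylsilyl (Si–H) ether of 24 | O=C1C[C@H]([Si](C)(C)c2ccccc2)[C@H](CO[Si](c2ccccc2)(c2ccccc2)C(C)(C)C)/C=C/[C@H](CCO[SiH](C)C)[C@H]2C[C@]1(C)OC(C)(C)O2 | intermediate
26 | trans-fused 1-oxa-2-silacyclohexane (Si on C6, O on C12) | O=C1C[C@H]([Si](C)(C)c2ccccc2)[C@H](CO[Si](c2ccccc2)(c2ccccc2)C(C)(C)C)C[C@@H]3[C@H](CCO[Si]3(C)C)[C@H]2C[C@]1(C)OC(C)(C)O2 | intermediate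
27 | C6/C12 diol, C5 methylene | O=C1C[C@H]([Si](C)(C)c2ccccc2)[C@H](CO[Si](c2ccccc2)(c2ccccc2)C(C)(C)C)C[C@@H](O)[C@H](CCO)[C@H]2C[C@]1(C)OC(C)(C)O2 | intermediate
28 | trans-fused 6,12-lactone with C1 ketone and C3 SiMe2Ph | O=C1C[C@H]([Si](C)(C)c2ccccc2)[C@H](CO[Si](c2ccccc2)(c2ccccc2)C(C)(C)C)C[C@H]3OC(=O)C[C@@H]3[C@H]2C[C@]1(C)OC(C)(C)O2 | intermediate
29 | C1 alcohol of 28 (C1 epimers) | OC1C[C@H]([Si](C)(C)c2ccccc2)[C@H](CO[Si](c2ccccc2)(c2ccccc2)C(C)(C)C)C[C@H]3OC(=O)C[C@@H]3[C@H]2C[C@]1(C)OC(C)(C)O2 | intermediate
30 | C11 dimethylaminomethyl lactone | OC1C[C@H]([Si](C)(C)c2ccccc2)[C@H](CO[Si](c2ccccc2)(c2ccccc2)C(C)(C)C)C[C@H]3OC(=O)C(CN(C)C)[C@@H]3[C@H]2C[C@]1(C)OC(C)(C)O2 | intermediate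
31 | C11 trimethylammoniomethyl lactone iodide | OC1C[C@H]([Si](C)(C)c2ccccc2)[C@H](CO[Si](c2ccccc2)(c2ccccc2)C(C)(C)C)C[C@H]3OC(=O)C(C[N+](C)(C)C)[C@@H]3[C@H]2C[C@]1(C)OC(C)(C)O2.[I-] | intermediate
32 | α-methylene lactone with C1–OH and C3 SiMe2Ph | OC1C[C@H]([Si](C)(C)c2ccccc2)[C@H](CO[Si](c2ccccc2)(c2ccccc2)C(C)(C)C)C[C@H]3OC(=O)C(=C)[C@@H]3[C@H]2C[C@]1(C)OC(C)(C)O2 | intermediate
33 | C1/C3 diol (C3–OH with the configuration of the former C–Si bond) | OC1C[C@H](O)[C@H](CO[Si](c2ccccc2)(c2ccccc2)C(C)(C)C)C[C@H]3OC(=O)C(=C)[C@@H]3[C@H]2C[C@]1(C)OC(C)(C)O2 | intermediate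
34 | cyclodecane-1,3-dione with α-methylene lactone, C8/C10 acetonide and C15 silyl ether | O=C1CC(=O)[C@H](CO[Si](c2ccccc2)(c2ccccc2)C(C)(C)C)C[C@H]3OC(=O)C(=C)[C@@H]3[C@H]2C[C@]1(C)OC(C)(C)O2 | intermediate
35 | 8-O-deangeloyl-15-O-(tert-butyldiphenylsilyl) derivative of the target | C=C1C(=O)O[C@@H]2C[C@@H](CO[Si](c3ccccc3)(c3ccccc3)C(C)(C)C)C3=CC(=O)[C@](C)(C[C@@H](O)[C@@H]12)O3 | intermediate
36 | angelic acid, (Z)-2-methylbut-2-enoic acid | C/C=C(/C)C(=O)O | starting material
37 | angelic 2,4,6-trichlorobenzoic anhydride | C/C=C(/C)C(=O)OC(=O)c1c(Cl)cc(Cl)cc1Cl | intermediate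
38 | 15-O-(tert-butyldiphenylsilyl) ether of the target | C=C1C(=O)O[C@@H]2C[C@@H](CO[Si](c3ccccc3)(c3ccccc3)C(C)(C)C)C3=CC(=O)[C@](C)(C[C@@H](OC(=O)/C(C)=C\C)[C@@H]12)O3 | intermediate
39 | CNP0108636.1 (4S,6R,7S,8R,10S; germacrane numbering) | C=C1C(=O)O[C@@H]2C[C@@H](CO)C3=CC(=O)[C@](C)(C[C@@H](OC(=O)/C(C)=C\C)[C@@H]12)O3 | target

## Step count and least certain steps

Total: 21 steps. Longest linear sequence: 20 steps (steps 1, 2 and 4 to 21, from phenol 1); step 3 is a one-step side branch.

**Step 12 (key step).** The most likely failure is leakage through a boat transition state. The Z-alkene places the silyloxymethyl group axial in the chair, 1,3 to the hydrogens on C2 and C6, which narrows the chair/boat gap and would erode the configuration at C4. Alkoxide-triggered cleavage could also compete at the temperature the shift needs.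
Fallback: the uncharged siloxy-Cope variant. It sets out from 20, which is silylated with N-(trimethylsilyl)imidazole to the C1 trimethylsilyl ether F1. Heating F1 in degassed o-dichlorobenzene at about 190 °C should give the ring-expanded trimethylsilyl enol ether F2 through the same chair without a basic oxygen in the molecule. PPTS in methanol cleaves both the enol ether and the MOP ether, and the route is rejoined at 24.

**Step 13.** The risks are poor regiocontrol of the Si–H addition (the seven-membered endo mode would put silicon on C5), alkene migration under the platinum hydride, and addition through the other conformer of the trans-cyclodecene, which would give the cis-fused isomer. The six-membered exo closure onto an internal, strained alkene is less secure than the usual five-membered mode.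
Fallback: untethered syn dihydroxylation and deoxygenation. From 24, OsO4 (cat.) with N-methylmorpholine N-oxide gives the 5,6,12-triol F3. TEMPO/PhI(OAc)2 closes the 5-hydroxy lactone F4. 1,1′-Thiocarbonyldiimidazole gives the imidazolyl thiocarbonate F5, and Barton–McCombie reduction with Bu3SnH and AIBN rejoins the route at 28. In this fallback the face of attack rests on peripheral approach to the ring and no longer on a tether.

**Step 2.** The risk is insufficient enantioselection, because both flanks of the ketone are sp2 carbons and differ only by the methyl group; methyl transfer from zinc may also compete.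
Fallback: run the same addition on a 2-substituted cyclohexenone, the substrate class for which this catalyst is established, and restore the second alkene afterwards. From 2, H2 with RhCl(PPh3)3 reduces the unsubstituted alkene to 4,4-dimethoxy-2-methylcyclohex-2-en-1-one F6. Addition of 5 under the conditions of step 2 gives the allylic alcohol ketal F7, and aqueous oxalic acid gives the hydroxy enone F8. LiN(i-Pr)2 (2.2 equiv) and Me3SiCl give the bis-silylated dienol ether F9, Saegusa–Ito oxidation with Pd(OAc)2 in MeCN gives the silylated dienone F10, and K2CO3 in MeOH rejoins the route at 7.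

**Step 4.** The risk is 1,2-addition to the ketone or loss of the syn delivery, since alkynyl Grignard reagents are the least willing partners in conjugate addition.
Fallback: a covalently bound aluminium reagent. It sets out from 9, which with n-BuLi and then Me2AlCl gives the dimethyl(alkynyl)alane F11. Quinol 7 protonolyses one Al–Me bond to give the aluminium alkoxide F12, which should hand the alkynyl group from aluminium to C6 on the oxygen-bearing face. Aqueous work-up rejoins the route at 11.

**Step 9.** The risks are retro-aldol opening of the tertiary β-hydroxy ketone once its alkoxide forms, and incomplete equatorial attack at C8.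

## Further compounds

F1 | step 12 | C1 O-trimethylsilyl ether of 20 | C[Si](C)(C)O[C@@]1(/C=C/[Si](C)(C)c2ccccc2)[C@@H](/C=C\CO[Si](c2ccccc2)(c2ccccc2)C(C)(C)C)[C@H](CCOC(C)(C)OC)[C@H]2C[C@]1(C)OC(C)(C)O2
F2 | step 12 | trimethylsilyl enol ether of 23 (C1=C2) | C[Si](C)(C)O/C1=C\[C@H]([Si](C)(C)c2ccccc2)[C@H](CO[Si](c2ccccc2)(c2ccccc2)C(C)(C)C)/C=C/[C@H](CCOC(C)(C)OC)[C@H]2C[C@]1(C)OC(C)(C)O2
F3 | step 13 | 5,6,12-triol from syn dihydroxylation of 24 | O=C1C[C@H]([Si](C)(C)c2ccccc2)[C@H](CO[Si](c2ccccc2)(c2ccccc2)C(C)(C)C)[C@H](O)[C@@H](O)[C@H](CCO)[C@H]2C[C@]1(C)OC(C)(C)O2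
F4 | step 13 | 5-hydroxy derivative of lactone 28 | O=C1C[C@H]([Si](C)(C)c2ccccc2)[C@H](CO[Si](c2ccccc2)(c2ccccc2)C(C)(C)C)[C@H](O)[C@H]3OC(=O)C[C@@H]3[C@H]2C[C@]1(C)OC(C)(C)O2
F5 | step 13 | C5 O-(imidazol-1-ylthiocarbonyl) derivative of F4 | O=C1C[C@H]([Si](C)(C)c2ccccc2)[C@H](CO[Si](c2ccccc2)(c2ccccc2)C(C)(C)C)[C@H](OC(=S)n4ccnc4)[C@H]3OC(=O)C[C@@H]3[C@H]2C[C@]1(C)OC(C)(C)O2
F6 | step 2 | 4,4-dimethoxy-2-methylcyclohex-2-en-1-one | CC1=CC(OC)(OC)CCC1=O
F7 | step 2 | 1-[(E)-2-(dimethylphenylsilyl)ethenyl]-4,4-dimethoxy-2-methylcyclohex-2-en-1-ol (C1 as in 6) | COC1(OC)CC[C@@](O)(/C=C/[Si](C)(C)c2ccccc2)C(C)=C1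
F8 | step 2 | 4-[(E)-2-(dimethylphenylsilyl)ethenyl]-4-hydroxy-3-methylcyclohex-2-en-1-one (C4 as in 7) | O=C1CC[C@@](O)(/C=C/[Si](C)(C)c2ccccc2)C(C)=C1
F9 | step 2 | bis(trimethylsilyl) dienol ether of F8 | C[Si](C)(C)OC1=CC[C@@](O[Si](C)(C)C)(/C=C/[Si](C)(C)c2ccccc2)C(C)=C1
F10 | step 2 | O-trimethylsilyl ether of 7 | O=C1C=C[C@@](O[Si](C)(C)C)(/C=C/[Si](C)(C)c2ccccc2)C(C)=C1
F11 | step 4 | [3-(tert-butyldiphenylsilyloxy)prop-1-ynyl]dimethylaluminium | C[Al](C)C#CCO[Si](c1ccccc1)(c1ccccc1)C(C)(C)C
F12 | step 4 | methyl(alkynyl)aluminium alkoxide of 7 | C[Al](C#CCO[Si](c3ccccc3)(c3ccccc3)C(C)(C)C)O[C@@]1(/C=C/[Si](C)(C)c2ccccc2)C=CC(=O)C=C1C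
A1 | alternative 1 | trans-fused 6,12-lactone with C13 acetoxymethyl, C15 trichloroethyl carbonate and C8 chloroacetate | CC(=O)OC[C@H]1C(=O)O[C@@H]2C[C@@H](COC(=O)OCC(Cl)(Cl)Cl)C3=CC(=O)[C@](C)(C[C@@H](OC(=O)CCl)[C@@H]12)O3
A2 | alternative 2 | ten-membered C6 alcohol with C4 exocyclic methylene, C8 angelate and C12 O-tert-butyldimethylsilyl ether | O[C@@H]1CC(=C)C2=CC(=O)[C@](C)(C[C@@H](OC(=O)/C(C)=C\C)[C@H]1C(=C)CO[Si](C)(C)C(C)(C)C)O2
A3 | alternative 3 | methylene ethyl acetal with a 2,2,6,6-tetramethylpiperidin-1-yloxy group on C8 and C15 O-tert-butyldimethylsilyl ether | C=C1[C@@H](OCC)O[C@@H]2C[C@@H](CO[Si](C)(C)C(C)(C)C)C3=CC(=O)[C@](C)(C[C@@H](ON4C(C)(C)CCCC4(C)C)[C@@H]12)O3
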